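## Structural features

The target is a bicyclic peroxylactone: a 1,2-dioxane (ring A: O–O, C3, C4, C5, C6) cis-fused along C3–C4 to a γ-butyrolactone (ring B: C1(=O), C2H2, C3, C4 and the ring oxygen on C4). The locants are those of the six-carbon lactone chain, C1 being the carbonyl carbon and C6 the peroxy carbon that carries the side chain. C6 is a fully substituted peroxide carbon with a methyl group and an unbranched, saturated 10-phenyldecyl chain; C4 is fully substituted with a methyl group and the lactone oxygen; C3 is a CH carrying the second peroxide oxygen. The stereocentres are C3 (R) and C4 (R), adjacent at the ring fusion, and C6 (S), separated from C4 by the C5 methylene. The decyl chain on C6, the C2 arm on C3 and the lactone oxygen on C4 lie on one face of ring A, and both methyl groups lie on the other. The O–O bond is the fragile element: it will not survive catalytic hydrogenation, phosphines or low-valent metals, and the C3–H next to it allows a base-induced Kornblum–DeLaMare-type fragmentation; the lactone is sensitive to hydroxide. The real difficulty is to make both C–O bonds of one peroxide, one at a tertiary carbon, with defined relative configuration across the 1,4-distance C3/C6, and then to reach one enantiomer although nothing near C6 offers a handle for asymmetric induction. The key step exploits the 1,4-relationship of C3 and C6 through C4–C5: ring A without its O–O unit is the diene C3=C4(CH3)–C5=C6(CH3)(chain), so both peroxide bonds can form in one (4+2) addition of oxygen. The C4=C5 alkene that remains is γ,δ to the carboxyl carbon C1 and can close ring B onto C4.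

## Logic of the disconnections

**16 ⇒ 15 ⇒ 14.** The lactone bond C4–O of ring B is cut, after C5–H has been exchanged for C5–I. A carboxyl group three atoms from a trisubstituted alkene is the retron of an electrophile-triggered lactonisation, and the short tether from C3 can deliver oxygen to C4 only on its own face, so C4 needs no separate control. The gain is the loss of ring B and of the C4 (and transient C5) stereocentres, leaving the monocyclic acid 14. The forward steps must attack the methyl-bearing C4 in the five-membered mode under conditions mild enough for an allylic peroxide, and must then remove iodine from C5 by a radical chain that leaves the neighbouring O–O bond alone.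

**14 ⇒ 13 ⇒ 12.** The peroxide bonds C3–O and C6–O are cut together, releasing the O–O unit as a two-atom dienophile and opening ring A to a diene. This disconnection carries the plan: it removes a ring, both heteroatom bonds and both remaining stereocentres at once and arrives at the achiral acid 12. Neither face of 12 is distinguished, so the forward reaction can only give racemic 13, and 14 has to be taken from 13 by separation of the enantiomers. The forward step demands a geometrically pure (3E,5E)-diene that can reach the s-cis conformation, and a cycloaddition that outruns the ene reaction.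

**12 ⇒ 11 ⇒ 6 + 8.** After the carboxyl O–H is exchanged for O–Si, the central sp2–sp2 bond C4–C5 is cut. This gives two pieces of unequal size, each with one trisubstituted alkene whose geometry can be fixed by a syn addition to an alkyne, and makes the route convergent. The silyl ester is chosen because the acidic proton cannot pass through the organometallic steps and because base-free unmasking avoids drawing the skipped diene into conjugation with C1. The forward coupling (through 9 and 10) must place the metal on the methyl-bearing carbon of 8 and retain configuration at both alkenyl carbons.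

**6 ⇒ 5 ⇒ 4.** The C5–I and C6–CH3 bonds are cut, corresponding to syn addition of a methyl–metal bond across a terminal alkyne and exchange of the metal for iodine. The trisubstituted E-iodoalkene is thereby reduced to a terminal alkyne with no stereochemical element. The forward step must deliver methyl to the internal carbon and keep the syn relationship through the iodination.

**4 ⇒ 3 ⇒ 2 ⇒ 1.** The C6–C7 bond between alkyne and chain is cut, giving a two-carbon acetylide unit and the primary bromide 3, which goes back through alcohol 2 to acid 1 by exchange of C–Br for C–O and adjustment of oxidation level. The gain is a purchasable chain that already holds the phenyl group and all ten methylenes. The forward steps require only clean SN2 chemistry at an unhindered primary carbon.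

**8 ⇒ 7.** The O–Si bond is cut, leading back to the purchasable acid 7. The forward silylation must avoid strong base, because a 3-alkynoate isomerises easily to an allenoate.

## Other disconnections considered

**Alternative 1:** The cuts are C5–C6 in ring A and C4–O in ring B.
- Forward key step: the mixed peroxyketal tert-butyl (3R)-3-[(2-methoxy-12-phenyldodec-3-yn-2-yl)peroxy]-4-methylpent-4-enoate A1 would be ionised by TMSOTf to a propargylic peroxycarbenium ion at C6. The isopropenyl CH2 would attack it to close ring A, and the tertiary cation at C4 would be captured by the ester carbonyl with loss of the tert-butyl group, closing ring B. The product would be the alkynyl bicycle A2, the C7≡C8 analogue of the target (an alkyne, so four hydrogens short of it).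
- In its favour: both rings and the stereocentres C4 and C6 would arise in one operation, and there is no ene channel. C3 would be carried in from a non-racemic allylic hydroperoxide, so absolute configuration could be built in. On that point, and on the number of steps after the key step (one saturation of the alkyne against a resolution, a lactonisation and a reduction), it would be the better plan.
- Against it here: the configuration at C6 would rest on how well a chair-like transition state tells a methyl group from a slim alkynyl group on a planar cation, a weaker control element than the alkene geometry that fixes C3/C6 in the chosen plan. The C4 cation could lose a proton instead of being trapped, and the peroxycarbenium ion has fragmentation pathways through O–O heterolysis. A1 needs an enantioenriched secondary hydroperoxide and a peroxyketalisation, so the way to it would not be shorter than the way to 12. The triple bond would afterwards have to be saturated with diimide, since catalytic hydrogenation would cleave the peroxide.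
- Comparison: structurally A2 holds more of the target than 13 does; mechanistically it is a cationic cascade with several exits where the chosen step is one pericyclic event; in overall step count the two would be about equal.

**Alternative 2:** The cut is the C4=C5 bond of ring A at the dihydrodioxine level.
- Forward key step: second-generation Grubbs catalyst would join the isopropenyl group on C3 with the vinyl group on C6 of the bis-allylic peroxyketal tert-butyl (3R)-3-[(2-methoxybut-3-en-2-yl)peroxy]-4-methylpent-4-enoate A3. This would give tert-butyl 2-[(3R)-6-methoxy-4,6-dimethyl-3,6-dihydro-1,2-dioxin-3-yl]acetate A4 as both C6 anomers.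
- In its favour: ruthenium carbene catalysts of this kind are known to tolerate dialkyl peroxides, and there is no ene competition, so in the cleanliness of the ring closure itself it would be the equal or the better of the chosen step. C3 would again come from a non-racemic hydroperoxide, which is better than the chosen plan on absolute configuration. The alkene ends at C4=C5, exactly where the chosen plan needs it, so the endgame would be equal.
- Against it here: A4 lacks the 10-phenyldecyl chain and carries a methoxy group on C6. The chain would have to be introduced afterwards through a cyclic, allylic peroxycarbenium ion and a carbon nucleophile. Regiochemistry (C6 against C4) and facial selectivity (governed only by the remote C3 substituent) would both be open, and a saturated ten-carbon nucleophile is not a typical partner for such ions. The metathesis itself would have to form a trisubstituted alkene from two hindered partners, and prolonged heating with ruthenium puts the O–O bond at risk.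
- Comparison: structurally A4 is ring A without the full skeleton, whereas 13 contains every carbon of the target; in step economy the alternative would be longer, because the C6 quaternary centre is still to be made and the same two-step lactonisation follows.

**Alternative 3:** The cuts are C4–C5, C6–O and O–C3, a three-component assembly of ring A.
- Forward key step: Mn(OAc)3 would oxidise ethyl 2-methyl-3-oxopropanoate A5 to a radical at the carbon that becomes C4, which would add to the CH2 terminus of (11-methyldodec-11-en-1-yl)benzene A6. The tertiary C6 radical would trap ground-state oxygen and the peroxyl oxygen would close onto the aldehyde, giving the dioxanol ethyl 3-hydroxy-4,6-dimethyl-6-(10-phenyldecyl)-1,2-dioxane-4-carboxylate A7.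
- In its favour: it is very convergent, A5 and A6 are simple and achiral, and no photochemistry or diene geometry is involved. In the number of steps up to ring A it would be better than the chosen plan, and on absolute configuration it would be equal (both give racemic material).
- Against it here: A7 does not map cleanly onto the target. C4 carries an ester carbon where the target needs the lactone oxygen, and C3 is a hemiperoxyacetal carbon without the two-carbon arm C2–C1. Repair would need a carbon-to-oxygen exchange at a quaternary centre next to a peroxide and a C-substitution at C3 through a peroxycarbenium ion, neither with stereocontrol. The radical step also leaves the C4/C6 relationship uncontrolled.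
- Comparison: structurally 13 has every carbon and the right oxidation pattern in place; mechanistically a radical chain with trivalent manganese stands against one concerted cycloaddition; in step economy the alternative is short up to A7 but long and uncertain afterwards.

Key step: step 8

Assumption: 1 and 7 are taken as purchasable; locants C1–C6 are those of the lactone chain defined above.
Assumption: the elution order in step 9 cannot be foreseen. The fraction that is 14 is to be identified by anomalous-dispersion X-ray analysis of the iodide 15, or by chiroptical comparison of 16 with reference data.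

## Route

**Step 1**
Reactants: 1 10-phenyldecanoic acid
Product: 2 10-phenyldecan-1-ol
Conditions: LiAlH4, THF, 0 °C → reflux; aq. NaOH work-up
Reagents that add atoms: none
Why: Hydride reduction of a carboxylic acid to the primary alcohol; the phenyl ring and the chain are inert and no stereocentre is involved.

**Step 2**
Reactants: 2 10-phenyldecan-1-ol
Product: 3 (10-bromodecyl)benzene
Conditions: CBr4, PPh3, CH2Cl2, 0 °C → rt
Reagents that add atoms: carbon tetrabromide, BrC(Br)(Br)Br
Why: Appel reaction; the alkoxyphosphonium ion is displaced by bromide in an SN2 process at the primary carbon under neutral conditions.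

**Step 3**
Reactants: 3 (10-bromodecyl)benzene
Product: 4 12-phenyldodec-1-yne
Conditions: LiC≡CH·H2NCH2CH2NH2, DMSO, 10 °C → rt
Reagents that add atoms: lithium acetylide (ethylenediamine complex), [Li]C#C
Why: SN2 alkylation of an acetylide by an unhindered primary bromide in a dipolar aprotic solvent forms the C6–C7 bond and should give the terminal alkyne without isomerisation.

**Step 4**
Reactants: 4 12-phenyldodec-1-yne
Product: 6 [(11E)-12-iodo-11-methyldodec-11-en-1-yl]benzene, via alkenyldimethylalane 5 (not isolated)
Conditions: AlMe3 (2 equiv), Cp2ZrCl2 (0.25 equiv), CH2Cl2, 0 °C → rt; then I2, THF, −30 → 0 °C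
Reagents that add atoms: trimethylaluminium, C[Al](C)C; iodine, II
Why: Zirconium-catalysed methylalumination (carboalumination) adds CH3 and Al syn across the terminal alkyne with methyl on the internal carbon, and iodinolysis of the C–Al bond proceeds with retention, so the E-iodoalkene (iodine trans to the chain) should result.

**Step 5**
Reactants: 7 pent-3-ynoic acid
Product: 8 triisopropylsilyl pent-3-ynoate
Conditions: (i-Pr)3SiCl, imidazole (1.1 equiv), CH2Cl2, 0 °C
Reagents that add atoms: chlorotriisopropylsilane, CC(C)[Si](Cl)(C(C)C)C(C)C
Why: O-Silylation of the carboxylate gives a bulky silyl ester that resists Zr–H reduction and can later be removed without base; a weak base at 0 °C is chosen to avoid propargyl–allenyl isomerisation of the 3-alkynoate.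

**Step 6**
Reactants: 8 triisopropylsilyl pent-3-ynoate; 6 [(11E)-12-iodo-11-methyldodec-11-en-1-yl]benzene
Product: 11 triisopropylsilyl (3E,5E)-4,6-dimethyl-16-phenylhexadeca-3,5-dienoate, via alkenylzirconocene chloride 9 (not isolated), via alkenylzinc chloride 10 (not isolated)
Conditions: 8 (1.5 equiv), Cp2Zr(H)Cl (1.8 equiv), THF, rt → 40 °C; ZnCl2, THF, 0 °C; then 6, Pd(PPh3)4 (5 mol %), THF, rt → 40 °C
Reagents that add atoms: none
Why: Hydrozirconation adds Zr–H syn to the internal alkyne and, after equilibration with a slight excess of hydride, should place zirconium on the less hindered methyl-bearing carbon C4; transmetalation to zinc and Negishi coupling at zerovalent palladium join C4 to C5 with retention at both alkenyl carbons, giving the (3E,5E)-diene.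

**Step 7**
Reactants: 11 triisopropylsilyl (3E,5E)-4,6-dimethyl-16-phenylhexadeca-3,5-dienoate
Product: 12 (3E,5E)-4,6-dimethyl-16-phenylhexadeca-3,5-dienoic acid
Conditions: HF·pyridine, pyridine, THF, 0 °C
Reagents that add atoms: none
Why: Fluoride-induced cleavage of the Si–O bond of the silyl ester frees the acid under buffered, non-basic conditions, so the skipped diene should not move into conjugation with the carboxyl group and its geometry is kept.

**Step 8**
Reactants: 12 (3E,5E)-4,6-dimethyl-16-phenylhexadeca-3,5-dienoic acid
Product: 13 racemic 2-[(3R,6S)-4,6-dimethyl-6-(10-phenyldecyl)-3,6-dihydro-1,2-dioxin-3-yl]acetic acid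
Conditions: O2 (1 atm), tetraphenylporphyrin (cat.), visible light, CH2Cl2, 0 °C
Reagents that add atoms: dioxygen, O=O
Why: Triplet-excited tetraphenylporphyrin transfers energy to ground-state O2, and the singlet oxygen formed adds as a two-atom dienophile across C3 and C6 of the s-cis conformer of 12 in a concerted suprafacial (4+2) cycloaddition. The closest known reaction type is the singlet-oxygen endoperoxidation of acyclic alkyl-substituted 1,3-dienes to 3,6-dihydro-1,2-dioxines. Ring A is closed by the cycloaddition itself: both C–O bonds form in one pericyclic event on one face of the diene, leaving the C4=C5 alkene inside the six-membered ring. C3 and C6 are set relative to each other by the (3E,5E) geometry, because the two outward-pointing groups (the C2 arm and the decyl chain) must end cis, with the inward hydrogen and methyl cis on the other face. Neither face of the achiral diene is favoured, so 13 should form as the racemate and the absolute configuration is left to step 9. The step needs cycloaddition to win over ene reactions at the allylic C2, C7 and methyl hydrogens and over sensitised E/Z isomerisation. The C4 methyl group removes the usual preference for the s-trans conformer (there it would clash with the inward methyl on C6), the diene is electron-rich, and an aprotic chlorinated solvent at low temperature favours the cycloaddition; some ene by-product must still be expected and removed by chromatography.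

**Step 9**
Reactants: 13 racemic 2-[(3R,6S)-4,6-dimethyl-6-(10-phenyldecyl)-3,6-dihydro-1,2-dioxin-3-yl]acetic acid
Product: 14 2-[(3R,6S)-4,6-dimethyl-6-(10-phenyldecyl)-3,6-dihydro-1,2-dioxin-3-yl]acetic acid
Conditions: preparative SFC on amylose tris(3,5-dimethylphenylcarbamate), CO2/MeOH + 0.1% HCO2H
Reagents that add atoms: none
Why: Resolution by chromatography on a chiral stationary phase separates the enantiomers through transient diastereomeric adsorption complexes; the acidic modifier keeps the acid protonated and avoids amine additives, which could trigger Kornblum–DeLaMare cleavage at C3–H.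

**Step 10**
Reactants: 14 2-[(3R,6S)-4,6-dimethyl-6-(10-phenyldecyl)-3,6-dihydro-1,2-dioxin-3-yl]acetic acid
Product: 15 (3S,4R,4aS,7aR)-4-iodo-3,4a-dimethyl-3-(10-phenyldecyl)tetrahydrofuro[3,2-c][1,2]dioxin-6(3H)-one
Conditions: I2, NaHCO3, MeCN/H2O, 0 °C, dark
Reagents that add atoms: iodine, II
Why: Iodolactonisation: reversible iodonium formation on C4=C5 and anti attack of the carboxylate at the more substituted C4 (5-exo-trig, Markovnikov) close ring B; the two-atom tether from C3 forces the new C4–O bond cis to C3–C2, which sets C4 as required, with iodine on C5 trans to the lactone oxygen.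

**Step 11**
Reactants: 15 (3S,4R,4aS,7aR)-4-iodo-3,4a-dimethyl-3-(10-phenyldecyl)tetrahydrofuro[3,2-c][1,2]dioxin-6(3H)-one
Product: 16 (3S,4aR,7aR)-3,4a-dimethyl-3-(10-phenyldecyl)tetrahydrofuro[3,2-c][1,2]dioxin-6(3H)-one (target)
Conditions: Bu3SnH (2 equiv, 0.2 M), Et3B (cat.), air, toluene, 0 °C → rt
Reagents that add atoms: none
Why: Radical chain dehalogenation: Bu3Sn• abstracts iodine and the secondary C5 radical should take hydrogen from Sn–H faster than it can attack the O–O bond, whose rear side it cannot reach collinearly inside the same six-membered ring; the C5 stereocentre disappears and C3, C4 and C6 are untouched.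

## Compound list

1 | 10-phenyldecanoic acid | OC(=O)CCCCCCCCCc1ccccc1 | starting material
2 | 10-phenyldecan-1-ol | OCCCCCCCCCCc1ccccc1 | intermediate
3 | (10-bromodecyl)benzene | BrCCCCCCCCCCc1ccccc1 | intermediate
4 | 12-phenyldodec-1-yne | C#CCCCCCCCCCCc1ccccc1 | intermediate
5 | dimethyl[(1E)-2-methyl-12-phenyldodec-1-en-1-yl]alumane (not isolated) | C[Al](C)/C=C(\C)CCCCCCCCCCc1ccccc1 | intermediate
6 | [(11E)-12-iodo-11-methyldodec-11-en-1-yl]benzene | I/C=C(\C)CCCCCCCCCCc1ccccc1 | intermediate
7 | pent-3-ynoic acid | CC#CCC(=O)O | starting material
8 | triisopropylsilyl pent-3-ynoate | CC#CCC(=O)O[Si](C(C)C)(C(C)C)C(C)C | intermediate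
9 | chlorobis(η5-cyclopentadienyl)[(2E)-5-oxo-5-(triisopropylsilyloxy)pent-2-en-2-yl]zirconium (not isolated; cyclopentadienyl rings drawn σ-bound) | C/C(=C\CC(=O)O[Si](C(C)C)(C(C)C)C(C)C)[Zr](Cl)(C1C=CC=C1)C1C=CC=C1 | intermediate
10 | chloro[(2E)-5-oxo-5-(triisopropylsilyloxy)pent-2-en-2-yl]zinc (not isolated) | C/C([Zn]Cl)=C\CC(=O)O[Si](C(C)C)(C(C)C)C(C)C | intermediate
11 | triisopropylsilyl (3E,5E)-4,6-dimethyl-16-phenylhexadeca-3,5-dienoate | CC(C)[Si](OC(=O)C/C=C(C)/C=C(C)/CCCCCCCCCCc1ccccc1)(C(C)C)C(C)C | intermediate
12 | (3E,5E)-4,6-dimethyl-16-phenylhexadeca-3,5-dienoic acid | OC(=O)C/C=C(C)/C=C(C)/CCCCCCCCCCc1ccccc1 | intermediate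
13 | racemic 2-[(3R,6S)-4,6-dimethyl-6-(10-phenyldecyl)-3,6-dihydro-1,2-dioxin-3-yl]acetic acid (racemate; acetic acid arm and decyl chain cis; one enantiomer drawn) | C[C@]1(CCCCCCCCCCc2ccccc2)C=C(C)[C@@H](CC(=O)O)OO1 | intermediate
14 | 2-[(3R,6S)-4,6-dimethyl-6-(10-phenyldecyl)-3,6-dihydro-1,2-dioxin-3-yl]acetic acid (single enantiomer) | C[C@]1(CCCCCCCCCCc2ccccc2)C=C(C)[C@@H](CC(=O)O)OO1 | intermediate
15 | (3S,4R,4aS,7aR)-4-iodo-3,4a-dimethyl-3-(10-phenyldecyl)tetrahydrofuro[3,2-c][1,2]dioxin-6(3H)-one (cis-fused; iodine trans to the lactone oxygen) | C[C@]1(CCCCCCCCCCc2ccccc2)[C@H](I)[C@@]2(C)OC(=O)C[C@H]2OO1 | intermediate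
16 | (3S,4aR,7aR)-3,4a-dimethyl-3-(10-phenyldecyl)tetrahydrofuro[3,2-c][1,2]dioxin-6(3H)-one (CNP0407146.1) | C[C@]1(CCCCCCCCCCc2ccccc2)C[C@@]2(C)OC(=O)C[C@H]2OO1 | target

## Step count and least certain steps

Total step count: 11. Longest linear sequence: 10 steps (1 → 16 through steps 1–4 and 6–11); the two-step branch from 7 joins at step 6.

**Step 8 (key step).** Most likely failure: ene-type hydroperoxidation and sensitised double-bond isomerisation competing with the cycloaddition, because the inward methyl on C6 twists the diene out of the planar s-cis geometry that the concerted addition needs.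
Fallback: set out from 11 and replace singlet oxygen by ground-state O2 in a cation-radical chain oxygenation (catalytic tris(4-bromophenyl)aminium hexachloroantimonate, (4-BrC6H4)3N SbCl6, O2, CH2Cl2, −78 °C). This is a known way from electron-rich alkyl dienes to 3,6-dihydro-1,2-dioxines and has no ene channel. It should give racemic triisopropylsilyl 2-[(3R*,6S*)-4,6-dimethyl-6-(10-phenyldecyl)-3,6-dihydro-1,2-dioxin-3-yl]acetate F1; any trans isomer from the stepwise mechanism would have to be removed by chromatography. Desilylation with HF·pyridine as in step 7 returns to the route at 13.

**Step 6.** Most likely failure: Zr–H addition with the wrong orientation (zirconium on C3), partial reduction of the silyl ester by the excess hydride, or slow transmetalation and coupling of the hindered α-methyl alkenyl metal with loss of the iodide by reduction.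
Fallback: exchange the roles of the two partners. Setting out from 8, hydrozirconation (Cp2Zr(H)Cl, THF) followed by I2 should give triisopropylsilyl (3E)-4-iodopent-3-enoate F2, which can be freed from its regioisomer by chromatography before any C–C bond is made. Alkyne 4 is methylaluminated to 5 as in step 4 but not iodinated; after removal of volatiles, 5 is coupled directly with F2 (ZnCl2, Pd(PPh3)4, THF, rt). The sequence returns to the route at 11.

**Step 11.** Most likely failure: intramolecular attack of the C5 radical on the neighbouring peroxide oxygen, β-fragmentation, or attack of the stannyl radical on O–O, each opening ring A, because a carbon radical is generated directly beside the peroxide.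
Fallback: set out from 14 and close ring B by mercuricyclisation (Hg(OAc)2, THF/H2O, 0 °C) to the organomercurial (acetato)[(3S,4R,4aS,7aR)-3,4a-dimethyl-6-oxo-3-(10-phenyldecyl)hexahydrofuro[3,2-c][1,2]dioxin-4-yl]mercury F3. Reductive demercuration (NaBH4, aq. NaOH, 0 °C) proceeds through an alkylmercury hydride, a faster hydrogen donor than Sn–H, and returns to the route at 16.

**Step 10.** Most likely failure: capture of the iodonium ion in the six-membered mode at C5, reduction of the O–O bond by the iodide that accumulates, or bicarbonate-induced fragmentation at C3–H.
Fallback: set out from 14 and use selenolactonisation without iodide or base (N-(phenylseleno)phthalimide, cat. camphorsulfonic acid, CH2Cl2, 0 °C) to give (3S,4R,4aS,7aR)-3,4a-dimethyl-3-(10-phenyldecyl)-4-(phenylselanyl)tetrahydrofuro[3,2-c][1,2]dioxin-6(3H)-one F4. Radical deselenation (Bu3SnH, AIBN, toluene, 80 °C) returns to the route at 16.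

**Step 9.** Most likely failure: insufficient chiral recognition of a flexible long-chain acid on the stationary phase, so that the bands overlap.
Fallback: separate covalent diastereomers on ordinary silica. Setting out from 13, coupling with (S)-N-methyl-1-phenylethylamine (EDC·HCl, HOBt, CH2Cl2, 0 °C) should give N-methyl-N-[(1S)-1-phenylethyl]-2-[(3R,6S)-4,6-dimethyl-6-(10-phenyldecyl)-3,6-dihydro-1,2-dioxin-3-yl]acetamide F5 and N-methyl-N-[(1S)-1-phenylethyl]-2-[(3S,6R)-4,6-dimethyl-6-(10-phenyldecyl)-3,6-dihydro-1,2-dioxin-3-yl]acetamide F6. After chromatographic separation, iodolactonisation of F5 (I2, THF/H2O, 0 °C) proceeds through the cyclic iminium ether, whose hydrolysis expels the auxiliary amine, and returns to the route at 15.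

## Further compounds

F1 | step 8 | triisopropylsilyl 2-[(3R*,6S*)-4,6-dimethyl-6-(10-phenyldecyl)-3,6-dihydro-1,2-dioxin-3-yl]acetate (racemate; one enantiomer drawn) | C[C@]1(CCCCCCCCCCc2ccccc2)C=C(C)[C@@H](CC(=O)O[Si](C(C)C)(C(C)C)C(C)C)OO1
F2 | step 6 | triisopropylsilyl (3E)-4-iodopent-3-enoate | C/C(I)=C\CC(=O)O[Si](C(C)C)(C(C)C)C(C)C
F3 | step 11 | (acetato)[(3S,4R,4aS,7aR)-3,4a-dimethyl-6-oxo-3-(10-phenyldecyl)hexahydrofuro[3,2-c][1,2]dioxin-4-yl]mercury | C[C@]1(CCCCCCCCCCc2ccccc2)[C@H]([Hg]OC(C)=O)[C@@]2(C)OC(=O)C[C@H]2OO1
F4 | step 10 | (3S,4R,4aS,7aR)-3,4a-dimethyl-3-(10-phenyldecyl)-4-(phenylselanyl)tetrahydrofuro[3,2-c][1,2]dioxin-6(3H)-one | C[C@]1(CCCCCCCCCCc2ccccc2)[C@H]([Se]c3ccccc3)[C@@]2(C)OC(=O)C[C@H]2OO1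
F5 | step 9 | N-methyl-N-[(1S)-1-phenylethyl]-2-[(3R,6S)-4,6-dimethyl-6-(10-phenyldecyl)-3,6-dihydro-1,2-dioxin-3-yl]acetamide | C[C@]1(CCCCCCCCCCc2ccccc2)C=C(C)[C@@H](CC(=O)N(C)[C@@H](C)c2ccccc2)OO1
F6 | step 9 | N-methyl-N-[(1S)-1-phenylethyl]-2-[(3S,6R)-4,6-dimethyl-6-(10-phenyldecyl)-3,6-dihydro-1,2-dioxin-3-yl]acetamide | C[C@@]1(CCCCCCCCCCc2ccccc2)C=C(C)[C@H](CC(=O)N(C)[C@@H](C)c2ccccc2)OO1
A1 | alternative 1 | tert-butyl (3R)-3-[(2-methoxy-12-phenyldodec-3-yn-2-yl)peroxy]-4-methylpent-4-enoate (both ketal epimers) | COC(C)(C#CCCCCCCCCc1ccccc1)OO[C@H](CC(=O)OC(C)(C)C)C(C)=C
A2 | alternative 1 | (3R,4aR,7aR)-3,4a-dimethyl-3-(10-phenyldec-1-yn-1-yl)tetrahydrofuro[3,2-c][1,2]dioxin-6(3H)-one | C[C@]1(C#CCCCCCCCCc2ccccc2)C[C@@]2(C)OC(=O)C[C@H]2OO1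
A3 | alternative 2 | tert-butyl (3R)-3-[(2-methoxybut-3-en-2-yl)peroxy]-4-methylpent-4-enoate (both ketal epimers) | C=CC(C)(OC)OO[C@H](CC(=O)OC(C)(C)C)C(C)=C
A4 | alternative 2 | tert-butyl 2-[(3R)-6-methoxy-4,6-dimethyl-3,6-dihydro-1,2-dioxin-3-yl]acetate (both C6 anomers) | COC1(C)C=C(C)[C@@H](CC(=O)OC(C)(C)C)OO1
A5 | alternative 3 | ethyl 2-methyl-3-oxopropanoate | CCOC(=O)C(C)C=O
A6 | alternative 3 | (11-methyldodec-11-en-1-yl)benzene | C=C(C)CCCCCCCCCCc1ccccc1
A7 | alternative 3 | ethyl 3-hydroxy-4,6-dimethyl-6-(10-phenyldecyl)-1,2-dioxane-4-carboxylate (racemic mixture of diastereomers) | CCOC(=O)C1(C)CC(C)(CCCCCCCCCCc2ccccc2)OOC1O
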